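The data come from a simulation from invented constants, and the scatter is random.

By its reading at 50.0 min, Thursday's flask had made 6810 target per free enzyme charged. This ratio of target made to enzyme charged is the turnover number, and I reckoned the options with it.

| setting | Thursday's | Friday's | flask |
|---|---|---|---|
| substrate | 0.10 M | 0.10 M | 0.10 M |
| free enzyme | 0.01 mol% | 0.01 mol% | 0.01 mol% |
| temperature | 40 °C | 25 °C | 40 °C |
| remark | the very flask that is asked about, followed so far | run made earlier |  |
| time |  |  | 50 min |

| run | time / min | target / % |
|---|---|---|
| Thursday's | 3.00 | 35.8 |
| Thursday's | 10.0 | 50.1 |
| Thursday's | 20.0 | 57.6 |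
| Thursday's | 25.0 | 61.0 |
| Thursday's | 40.0 | 67.1 |
| Thursday's | 50.0 | 68.1 |
| Friday's | 6.00 | 21.2 |
| Friday's | 20.0 | 28.9 |
| Friday's | 40.0 | 33.8 |
| Friday's | 50.0 | 34.5 |
| Friday's | 80.0 | 38.4 |
| Friday's | 120 | 40.6 |

(each reading ± 0.5 percentage points)

- target that was removed still counts
- additions bring no volume worth counting

- green: at 50 min add free enzyme, 50.0% of the amount charged, then wait 25 min
- teal: at 50 min take out 90% of the target then present, then wait 25 min
- blue: change nothing and wait 25 min more
- red: at 50 min raise the temperature by 20 K, then wait 25 min

* target, in percent of the substrate first charged, at 50 min
* the option that brings most further target ("none" if no option brings more than 2 percentage points) (green / teal / blue / red / none)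
* target present, with what was taken out counted in, in percent of the substrate first charged, after green
* target present, with what was taken out counted in, in percent of the substrate first charged, after teal

My ladder for this flask began at one turnover: the first 3.00 min gave 3580 turnovers per free enzyme charged, on average 0.0503 s each. The next rung was minutes, for those 3.00 min earned about half of the target read at 50.0 min. The opening rate exceeded the rate between 20.0 min and 40.0 min by a factor of 25.1, much more than the factor of 3.04 between the substrate charged and the substrate unread as target at 40.0 min, so I read the excess as lost working enzyme. On the last rung, the 31.9% of substrate still unread as target came, by my reckoning at that late rate held steady, to 67.2 min, longer than the 25 min on offer.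

The first dose earned 7.1 percentage points between 25.0 min and 50.0 min, so I expected less than that from blue, and about as much from teal as from blue. That dose, fresh at the start, had reached a turnover number of 6100 by 25.0 min. If the added half dose matched it despite the lower substrate, it would earn 30 points, nearly all of what remained, for about 98.6%.

The forecast gave 68.3% (67.3% to 69.3%) now, 84.5% (80% to 89%) after green and 71.8% (70% to 74.5%) after teal. It chose green, noting “Red helps less and risks faster deactivation”. My figure for green stood higher than the top of the forecast's range.

The flask gave 68.7% at 50 min. Green brought 31 points, reaching >99.9%; blue and teal each brought 4.7 points, teal reaching 73.4%; red brought 2.9 points.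

    free enzyme → unfolded enzyme (k = 1.60 × 10⁻⁴ /s, Ea = 196 kJ/mol)
    substrate + free enzyme ⇌ complex (K = 110 /M, k = 2.20 × 10⁵ /M/s, Ea = 30.0 kJ/mol, ΔH = −11.0 kJ/mol)
    complex → free enzyme + target (k = 150 /s, Ea = 59.0 kJ/mol)
    2 complex → spent catalyst (k = 7100 /M/s, Ea = 30.0 kJ/mol)
    (constants at 40 °C)

Green's gain matched the 31% of substrate left at 50.0 min, against my 30 points. The same reckoning on the neighbouring flask, charged with 0.0025 mol% of free enzyme, a quarter of this flask's loading, gives 17.0% target at 50 min. That neighbour held 52.1%. Its turnover number was therefore 20800, which is 3.06 times the one read on Thursday's flask.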